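**Retrosynthetic overview**

1. Atoms are numbered along the target SMILES (C1–C2 ethyl, C3, C4, O5, C6, C8, C9 methyl, C10–C16, C17 methyl, C18, O20, N21, C22–C25, O26, C27, C28). The strategy rests on the C25 carbinol lying next to the quaternary spiro carbon C27, which joins the cyclopentane (ring A) to the seven-membered lactam, with C3 on C27 anti to O26: the retron of a 1,2-shift onto an epoxide carbon.
2. Key disconnection: spiro ketol (C28 ketone, C25 hydroxyl) from a cis-fused hydroxy epoxy decalin, C3 moving from C28 to C27 and contracting ring A from six to five members.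
3. Before it: ring A and C3 from an enantioselective ethyl addition to a quinone monoketal; lactone C (C4–O5–C6–C8–C10) by butenolide annulation and hydrogenation; C11 allyl by conjugate addition; ring B (C22–C25, C27, C28) by organocerium addition and ring-closing metathesis; hydroxyl-directed epoxidation.
4. After it: allyl to C13 aldehyde to sulfinimine; vinylogous Mannich addition and hydrogenation build lactone D (C14–C16, C18, O20); the C13 azide inserts into the C28–C22 bond (intramolecular Schmidt reaction) and closes both lactam rings.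
5. Ring order: A, lactone C, B, contraction of A, lactone D, the two lactam rings.

Key step: step 13

Assumption: the sense of induction in steps 1 and 18 is taken from the usual models (ligand-controlled ethyl delivery; open transition state with attack anti to the tert-butyl group of the s-cis sulfinimine), and the antipodal ligand or sulfinamide is used if the opposite sense is found.

Remark: the C11 side chain is carried as an allyl group through the key step (a spectator change), because one ozonolysis then gives the C13 aldehyde.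

**Route**

Step 1
Reactants: 1 4,4-dimethoxycyclohexa-2,5-dien-1-one
Product: 2 (R)-5-ethyl-4,4-dimethoxycyclohex-2-en-1-one
Conditions: Et2Zn, Cu(OTf)2 (2 mol %), binaphthol-derived N,N-bis(1-phenylethyl)phosphoramidite ligand (4 mol %), toluene, −25 °C
Reagents that add atoms: diethylzinc, CC[Zn]CC
Why: Copper–phosphoramidite catalysed enantioselective conjugate addition of a dialkylzinc desymmetrises the prochiral dienone, the ligand-controlled face selection setting C3, and the less reactive enone product resists a second addition.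

Step 2
Reactants: 2 (R)-5-ethyl-4,4-dimethoxycyclohex-2-en-1-one
Product: 3 (5R,6R)-5-ethyl-6-hydroxy-4,4-dimethoxycyclohex-2-en-1-one (ethyl and hydroxyl trans)
Conditions: NaN(SiMe3)2, THF, −78 °C; then 2-(phenylsulfonyl)-3-phenyloxaziridine
Reagents that add atoms: 2-(phenylsulfonyl)-3-phenyloxaziridine, O=S(=O)(c1ccccc1)N1OC1c1ccccc1
Why: Kinetic deprotonation at the only sp3 α-carbon (C4) and electrophilic enolate hydroxylation anti to the vicinal C3 ethyl group should give the trans hydroxy ketone, which is also the more stable diequatorial epimer.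

Step 3
Reactants: 3 (5R,6R)-5-ethyl-6-hydroxy-4,4-dimethoxycyclohex-2-en-1-one; 4 2-(diethoxyphosphoryl)propanoic acid
Product: 5 (1R,6R)-6-ethyl-5,5-dimethoxy-2-oxocyclohex-3-en-1-yl 2-(diethoxyphosphoryl)propanoate (epimers at the phosphonate carbon)
Conditions: N,N'-dicyclohexylcarbodiimide, 4-(dimethylamino)pyridine (cat.), CH2Cl2, 0 °C to rt
Reagents that add atoms: none
Why: Carbodiimide (Steglich) esterification of the secondary α-hydroxy ketone attaches the phosphonate that carries C6, C8 and C9 without touching a ring stereocentre.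

Step 4
Reactants: 5 phosphonate ester
Product: 6 (7R,7aR)-7-ethyl-6,6-dimethoxy-3-methyl-7,7a-dihydro-1-benzofuran-2(6H)-one (butenolide C8=C10, ring alkene C11=C27)
Conditions: LiCl, iPr2NEt, MeCN, rt
Reagents that add atoms: none
Why: Intramolecular Horner–Wadsworth–Emmons olefination of the C10 carbonyl by the tethered phosphonate closes lactone C as a butenolide under mild base that should leave C4 untouched; 6 is kept free of acid (loss of methanol would aromatise it) and is hydrogenated at once.

Step 5
Reactants: 6 dienyl butenolide ketal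
Product: 7 (3S,3aR,7R,7aS)-7-ethyl-6,6-dimethoxy-3-methylhexahydro-1-benzofuran-2(3H)-one (H4, H8, H10 cis)
Conditions: H2 (5 bar), 5% Rh on Al2O3, EtOAc, rt
Reagents that add atoms: none
Why: Heterogeneous hydrogenation saturates the disubstituted C11=C27 alkene and then adds hydrogen to the tetrasubstituted butenolide from the face of H4 (opposite the C4–C3 bond), which should give the cis-fused lactone with C8 and C10 as in the target, rhodium keeping allylic C–O hydrogenolysis low.

Step 6
Reactants: 7 saturated lactone ketal
Product: 8 (3S,3aR,7R,7aS)-7-ethyl-3-methylhexahydro-1-benzofuran-2,6-dione (C28 ketone)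
Conditions: pyridinium p-toluenesulfonate (cat.), acetone–H2O, rt
Reagents that add atoms: water, O
Why: Mild acid hydrolysis of the dimethyl ketal unveils the C28 ketone much faster than the ketone enolises, so C3, now α to the carbonyl and β to the lactone oxygen, should be kept.

Step 7
Reactants: 8 lactone ketone
Product: 10 (3S,3aR,7R,7aS)-7-ethyl-3-methyl-3a,7a-dihydro-1-benzofuran-2,6(3H,7H)-dione (enone C28=O/C27=C11), via trimethylsilyl enol ether 9 (not isolated)
Conditions: LiN(iPr)2, Me3SiCl, THF, −78 °C; then Pd(OAc)2, MeCN, rt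
Reagents that add atoms: none
Why: Kinetic deprotonation at the unhindered C27 methylene with in situ silylation (the C3 methine, whose enolate would expel the lactone carboxylate, is avoided) followed by Saegusa–Ito oxidation installs the enone under neutral conditions.

Step 8
Reactants: 10 enone lactone
Product: 12 Mannich base (C11 allyl trans to the C10–C8 bond; C27 dimethylaminomethyl as a mixture of C27 epimers), via allylated silyl enol ether 11 (not isolated)
Conditions: allylmagnesium bromide, CuBr·SMe2, Me3SiCl, THF, −78 °C; then Me2N=CH2+ I−, CH2Cl2, rt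
Reagents that add atoms: allylmagnesium bromide, C=CC[Mg]Br; dimethylmethyleneiminium iodide, C=[N+](C)C.[I-]
Why: Silyl-chloride-assisted conjugate addition of the allylcopper reagent occurs at C11 anti to the C10–C8 bond (convex face of the cis-fused bicycle), which sets C11, and the regiodefined silyl enol ether is then aminomethylated at C27 by the iminium salt (Mannich reaction).

Step 9
Reactants: 12 Mannich base
Product: 14 α-methylene ketone (C27=CH2; C28=O; C11 allyl), via trimethylammonium iodide 13 (not isolated)
Conditions: MeI, CH2Cl2, rt; then aq. NaHCO3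
Reagents that add atoms: none
Why: Exhaustive N-methylation and mild base-induced β-elimination of trimethylamine give the exocyclic enone and remove the C27 stereocentre.

Step 10
Reactants: 14 α-methylene ketone
Product: 15 tertiary alcohol (C28 hydroxyl cis to the C3 ethyl group; C28 pent-4-enyl; C27=CH2)
Conditions: pent-4-enylmagnesium bromide, CeCl3, THF, −78 °C
Reagents that add atoms: pent-4-enylmagnesium bromide, C=CCCC[Mg]Br
Why: The weakly basic organocerium reagent adds 1,2 to the enone carbonyl without enolising it, and attack anti to the vicinal C3 ethyl group and to the axial C11 allyl group (equatorial attack from the face of lactone C) should set C28 with the hydroxyl cis to the ethyl group.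

Step 11
Reactants: 15 diene alcohol
Product: 16 decalin allylic alcohol (ring B closed; C27=C25; C28 hydroxyl at the ring fusion)
Conditions: second-generation Grubbs catalyst RuCl2(=CHPh)(PCy3)(H2IMes) (5 mol %), CH2Cl2 (5 mM), 40 °C
Reagents that add atoms: none
Why: Ring-closing metathesis between the pentenyl terminus and the 1,1-disubstituted C27 methylene closes the six-membered ring B with loss of ethene, the closures onto the allyl group being four- or nine-membered and therefore slow.

Step 12
Reactants: 16 allylic alcohol
Product: 17 cis-fused hydroxy epoxy decalin (C28 carbinol; C27–C25 epoxide syn to the hydroxyl; C11 allyl; fused lactone C)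
Conditions: VO(acac)2 (5 mol %), t-BuOOH, CH2Cl2, 0 °C to rt
Reagents that add atoms: tert-butyl hydroperoxide, CC(C)(C)OO
Why: Hydroxyl-directed epoxidation through the vanadate ester of the tertiary allylic alcohol delivers oxygen to the C27=C25 alkene syn to the C28 hydroxyl, setting C25 and the epoxide face, while the isolated allyl alkene is left alone.

Step 13
Reactants: 17 hydroxy epoxy decalin
Product: 18 spiro[4.5] ketol (C28 ketone; C25 hydroxyl; quaternary C27; C3 anti to O26; C11 allyl)
Conditions: BF3·OEt2 (0.3 equiv), CH2Cl2, −78 to −40 °C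
Reagents that add atoms: none
Why: BF3 binds the epoxide oxygen and weakens its bond to the tertiary carbon C27; as that bond ionises, the C28–C3 σ bond lying antiperiplanar to it shifts to C27 while the C28 hydroxyl oxygen becomes the carbonyl. The closest known reaction type is the Lewis acid semipinacol rearrangement of 2,3-epoxy tertiary alcohols to β-hydroxy ketones with ring contraction. The cyclopentane (C3, C4, C10, C11, C27) is closed by a suprafacial 1,2-alkyl shift in which C3 displaces the epoxide oxygen at C27 from the rear (formally 3-exo-tet), contracting ring A. The single new stereocentre, spiro C27, is fixed by inversion at C27 and retention at C3, so C3 ends anti to the C25 oxygen whose configuration was set in step 12. The step needs C3 to migrate rather than C22, a hydride from C25 or C11, or capture by fluoride; in the cis-decalin the hydroxyl and epoxide are syn, so only C28–C3 is antiperiplanar to C27–O, C3 is the more substituted migrating carbon, and the push of the carbinol oxygen makes the shift concerted with ionisation at low temperature.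

Step 14
Reactants: 18 spiro ketol
Product: 19 C25 triisopropylsilyl ether of the spiro ketol
Conditions: iPr3SiOTf, 2,6-lutidine, CH2Cl2, −78 to 0 °C
Reagents that add atoms: triisopropylsilyl trifluoromethanesulfonate, CC(C)[Si](OS(=O)(=O)C(F)(F)F)(C(C)C)C(C)C
Why: Silylation of the hindered secondary alcohol with the silyl triflate blocks retro-aldol cleavage and lactol formation in the following steps, and the bulky silyl group should survive the later acid step.

Step 15
Reactants: 19 silyl ether
Product: 21 C13 aldehyde (C11–CH2–CHO), via ozonide 20 (not isolated)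
Conditions: O3, CH2Cl2, −78 °C; then Me2S
Reagents that add atoms: ozone, [O-][O+]=O
Why: Ozonolysis of the terminal alkene with reductive work-up gives the aldehyde, the ketone, lactone and silyl ether being inert.

Step 16
Reactants: 21 aldehyde; 22 (S)-2-methylpropane-2-sulfinamide
Product: 23 (S at sulfur, E)-N-tert-butanesulfinyl aldimine at C13
Conditions: CuSO4, CH2Cl2, rt
Reagents that add atoms: none
Why: Dehydrative condensation gives the (E)-sulfinimine at the aldehyde only, because the hindered α-quaternary C28 ketone does not condense under these conditions.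

Step 17
Reactants: 24 3-methylfuran-2(5H)-one
Product: 25 triisopropyl[(3-methylfuran-2-yl)oxy]silane
Conditions: iPr3SiOTf, Et3N, CH2Cl2, 0 °C
Reagents that add atoms: triisopropylsilyl trifluoromethanesulfonate, CC(C)[Si](OS(=O)(=O)C(F)(F)F)(C(C)C)C(C)C
Why: Soft enolisation and O-silylation of the butenolide give the aromatic 2-silyloxyfuran, a γ-nucleophilic dienolate equivalent.

Step 18
Reactants: 23 sulfinimine; 25 silyloxyfuran
Product: 26 butenolide sulfinamide (C13–N and C14–O syn; lactone D as its 3-methylbut-2-enolide)
Conditions: Me3SiOTf, CH2Cl2, −78 °C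
Reagents that add atoms: none
Why: Lewis acid promoted vinylogous Mannich (Mukaiyama–Mannich) addition of the furan γ-carbon to the imine face opposite the tert-butyl group of the s-cis sulfinimine should set C13, and the synclinal open transition state should give the C13/C14 syn (threo) relationship.

Step 19
Reactants: 26 butenolide sulfinamide
Product: 27 saturated lactone sulfinamide (C16 methyl cis to the C14 substituent)
Conditions: H2 (1 bar), 10% Pd on carbon, EtOAc, rt
Reagents that add atoms: none
Why: Hydrogen adds to the butenolide from the face opposite the C14 substituent, placing the C16 methyl cis to it, and nothing else in the molecule is reducible.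

Step 20
Reactants: 27 sulfinamide
Product: 28 C13 ammonium chloride
Conditions: HCl (4 M in 1,4-dioxane), MeOH, 0 °C
Reagents that add atoms: hydrogen chloride, Cl
Why: Brief acidic methanolysis cleaves the N–S bond and keeps the amine protonated, so it cannot attack the neighbouring lactone D, while the hindered triisopropylsilyl ether should survive.

Step 21
Reactants: 28 ammonium chloride
Product: 29 C13 azide
Conditions: imidazole-1-sulfonyl azide hydrogen sulfate, K2CO3, CuSO4·5H2O (1 mol %), MeOH, 0 °C to rt
Reagents that add atoms: imidazole-1-sulfonyl azide hydrogen sulfate, [N-]=[N+]=NS(=O)(=O)n1ccnc1.OS(=O)(=O)O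
Why: Copper-catalysed diazo transfer converts the primary amine into the azide with retention at C13, and the fast transfer at low temperature should outpace O-to-N acyl shift from lactone D.

Step 22
Reactants: 29 azido ketone
Product: 30 O-triisopropylsilyl bridged lactam (N21 bonded to C13, C22 and C28)
Conditions: TiCl4, CH2Cl2, 0 °C to rt
Reagents that add atoms: none
Why: In this intramolecular Schmidt reaction the azide adds to the activated C28 carbonyl through a six-membered azidohydrin whose chair (C14 lactone and C25 equatorial) holds C22 axial and antiperiplanar to an axial N–N2+ bond, so C22 should migrate to nitrogen with loss of N2 and close the six- and seven-membered lactam rings at once, whereas migration of the quaternary, oxygen-flanked C27 needs the equatorial diazonium wedged between the C14 lactone and the titanium-bound oxygen.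

Step 23
Reactants: 30 silyl-protected lactam
Product: 31 target CNP0120800.1
Conditions: HF·pyridine, THF, 0 °C to rt
Reagents that add atoms: none
Why: Fluoride cleaves the Si–O bond under mildly acidic, non-nucleophilic conditions that should spare the twisted lactam and both lactones.

**Compound list**

1 | 4,4-dimethoxycyclohexa-2,5-dien-1-one | COC1(OC)C=CC(=O)C=C1 | starting material
2 | (R)-5-ethyl-4,4-dimethoxycyclohex-2-en-1-one | CC[C@@H]1CC(=O)C=CC1(OC)OC | intermediate
3 | (5R,6R)-5-ethyl-6-hydroxy-4,4-dimethoxycyclohex-2-en-1-one | CC[C@@H]1[C@@H](O)C(=O)C=CC1(OC)OC | intermediate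
4 | 2-(diethoxyphosphoryl)propanoic acid (racemic) | CCOP(=O)(OCC)C(C)C(=O)O | starting material
5 | (1R,6R)-6-ethyl-5,5-dimethoxy-2-oxocyclohex-3-en-1-yl 2-(diethoxyphosphoryl)propanoate (phosphonate carbon unassigned) | CC[C@@H]1[C@@H](OC(=O)C(C)P(=O)(OCC)OCC)C(=O)C=CC1(OC)OC | intermediate
6 | (7R,7aR)-7-ethyl-6,6-dimethoxy-3-methyl-7,7a-dihydro-1-benzofuran-2(6H)-one | CC[C@@H]1[C@H]2OC(=O)C(C)=C2C=CC1(OC)OC | intermediate
7 | (3S,3aR,7R,7aS)-7-ethyl-6,6-dimethoxy-3-methylhexahydro-1-benzofuran-2(3H)-one | CC[C@@H]1[C@H]2OC(=O)[C@@H](C)[C@H]2CCC1(OC)OC | intermediate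
8 | (3S,3aR,7R,7aS)-7-ethyl-3-methylhexahydro-1-benzofuran-2,6-dione | CC[C@@H]1[C@H]2OC(=O)[C@@H](C)[C@H]2CCC1=O | intermediate
9 | trimethylsilyl enol ether of 8 (C27=C28–OSiMe3) | CC[C@@H]1[C@H]2OC(=O)[C@@H](C)[C@H]2CC=C1O[Si](C)(C)C | intermediate
10 | (3S,3aR,7R,7aS)-7-ethyl-3-methyl-3a,7a-dihydro-1-benzofuran-2,6(3H,7H)-dione | CC[C@@H]1[C@H]2OC(=O)[C@@H](C)[C@H]2C=CC1=O | intermediate
11 | C11-allyl trimethylsilyl enol ether (allyl trans to C10–C8) | CC[C@@H]1[C@H]2OC(=O)[C@@H](C)[C@H]2[C@H](CC=C)C=C1O[Si](C)(C)C | intermediate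
12 | C27-(dimethylaminomethyl) C11-allyl ketone (C27 unassigned) | CC[C@@H]1[C@H]2OC(=O)[C@@H](C)[C@H]2[C@H](CC=C)C(CN(C)C)C1=O | intermediate
13 | trimethylammonium iodide of 12 (C27 unassigned) | CC[C@@H]1[C@H]2OC(=O)[C@@H](C)[C@H]2[C@H](CC=C)C(C[N+](C)(C)C)C1=O.[I-] | intermediate
14 | α-methylene ketone (C27=CH2, C28=O, C11 allyl) | CC[C@@H]1[C@H]2OC(=O)[C@@H](C)[C@H]2[C@H](CC=C)C(=C)C1=O | intermediate
15 | C28 tertiary alcohol with pent-4-enyl group (hydroxyl cis to C3 ethyl) | CC[C@@H]1[C@H]2OC(=O)[C@@H](C)[C@H]2[C@H](CC=C)C(=C)[C@@]1(O)CCCC=C | intermediate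
16 | decalin allylic alcohol (C28–OH, C27=C25) | CC[C@@H]1[C@H]2OC(=O)[C@@H](C)[C@H]2[C@H](CC=C)C3=CCCC[C@@]13O | intermediate
17 | cis-fused hydroxy epoxy decalin (C28 carbinol, C27–C25 epoxide syn to OH, C11 allyl) | CC[C@@H]1[C@H]2OC(=O)[C@@H](C)[C@H]2[C@H](CC=C)[C@]23O[C@@H]3CCC[C@@]12O | intermediate
18 | spiro[4.5] ketol (C28 ketone, C25 hydroxyl, quaternary C27, C11 allyl) | CC[C@@H]1[C@H]2OC(=O)[C@@H](C)[C@H]2[C@H](CC=C)[C@]13C(=O)CCC[C@H]3O | intermediate
19 | C25 triisopropylsilyl ether of 18 | CC[C@@H]1[C@H]2OC(=O)[C@@H](C)[C@H]2[C@H](CC=C)[C@]13C(=O)CCC[C@H]3O[Si](C(C)C)(C(C)C)C(C)C | intermediate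
20 | ozonide (1,2,4-trioxolane) of 19 (trioxolane carbon unassigned) | CC[C@@H]1[C@H]2OC(=O)[C@@H](C)[C@H]2[C@H](CC4OCOO4)[C@]13C(=O)CCC[C@H]3O[Si](C(C)C)(C(C)C)C(C)C | intermediate
21 | C13 aldehyde | CC[C@@H]1[C@H]2OC(=O)[C@@H](C)[C@H]2[C@H](CC=O)[C@]13C(=O)CCC[C@H]3O[Si](C(C)C)(C(C)C)C(C)C | intermediate
22 | (S)-2-methylpropane-2-sulfinamide | CC(C)(C)[S@](=O)N | starting material
23 | (S at sulfur, E)-N-tert-butanesulfinyl aldimine | CC[C@@H]1[C@H]2OC(=O)[C@@H](C)[C@H]2[C@H](C/C=N/[S@@](=O)C(C)(C)C)[C@]13C(=O)CCC[C@H]3O[Si](C(C)C)(C(C)C)C(C)C | intermediate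
24 | 3-methylfuran-2(5H)-one | CC1=CCOC1=O | starting material
25 | triisopropyl[(3-methylfuran-2-yl)oxy]silane | Cc1ccoc1O[Si](C(C)C)(C(C)C)C(C)C | intermediate
26 | butenolide sulfinamide (C13–N/C14–O syn) | CC[C@@H]1[C@H]2OC(=O)[C@@H](C)[C@H]2[C@H](C[C@H]([C@H]4C=C(C)C(=O)O4)N[S@@](=O)C(C)(C)C)[C@]13C(=O)CCC[C@H]3O[Si](C(C)C)(C(C)C)C(C)C | intermediate
27 | saturated lactone D sulfinamide (C16 methyl cis to C14 substituent) | CC[C@@H]1[C@H]2OC(=O)[C@@H](C)[C@H]2[C@H](C[C@H]([C@H]4C[C@@H](C)C(=O)O4)N[S@@](=O)C(C)(C)C)[C@]13C(=O)CCC[C@H]3O[Si](C(C)C)(C(C)C)C(C)C | intermediate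
28 | C13 ammonium chloride | CC[C@@H]1[C@H]2OC(=O)[C@@H](C)[C@H]2[C@H](C[C@H]([C@H]4C[C@@H](C)C(=O)O4)[NH3+])[C@]13C(=O)CCC[C@H]3O[Si](C(C)C)(C(C)C)C(C)C.[Cl-] | intermediate
29 | C13 azido ketone | CC[C@@H]1[C@H]2OC(=O)[C@@H](C)[C@H]2[C@H](C[C@H]([C@H]4C[C@@H](C)C(=O)O4)N=[N+]=[N-])[C@]13C(=O)CCC[C@H]3O[Si](C(C)C)(C(C)C)C(C)C | intermediate
30 | O-triisopropylsilyl ether of the target | CC[C@@H]1[C@H]2OC(=O)[C@@H](C)[C@H]2[C@@H]2C[C@H]([C@H]3C[C@@H](C)C(=O)O3)N3CCC[C@@H](O[Si](C(C)C)(C(C)C)C(C)C)[C@@]12C3=O | intermediate
31 | CNP0120800.1 | CC[C@@H]1[C@H]2OC(=O)[C@@H](C)[C@H]2[C@@H]2C[C@H]([C@H]3C[C@@H](C)C(=O)O3)N3CCC[C@@H](O)[C@@]12C3=O | target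

**Step count**

Total: 23 steps. Longest linear sequence: 22 steps (steps 1–16 and 18–23; step 17 is a one-step branch).

**Steps most likely to fail**

Step 22 (Schmidt insertion). What may go wrong is migration of the wrong carbon: if the diazonium reacts from the equatorial position, the quaternary C27 shifts to nitrogen instead of C22 and nitrogen is inserted on the wrong side of C28, giving a ring-fused instead of the bridged lactam. The fallback sets out from 28 and returns at 30, forming the N21–C22 bond and the amide bond in separate, regiochemically unambiguous events. The ammonium salt 28 is converted into the tert-butyl carbamate F1 (Boc2O, NaHCO3). Soft enolisation (Me3SiOTf, Et3N) gives the silyl enol ether F2, the only enol ether this α-quaternary ketone can form. Ozonolysis (O3, then Me2S) cleaves exactly the C28–C22 bond to the seco acid aldehyde F3. Removal of the carbamate (CF3CO2H) and reductive amination at high dilution (NaBH(OAc)3) close the nine-membered amino acid F4 through N21–C22. Transannular lactamisation with 2-chloro-1-methylpyridinium iodide and Et3N, the known way to medium-bridged lactams of this ring size, then gives 30.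

Step 18 (vinylogous Mannich addition). What may go wrong is poor simple diastereoselectivity (C13/C14 anti instead of syn) or the opposite sense of auxiliary control. The fallback sets out from aldehyde 21 and returns at azide 29, fixing C13 and C14 by reagent control and taking C16 from a chiral sulfone. Julia–Kocienski olefination of 21 with methyl (R)-2-methyl-4-[(1-phenyl-1H-tetrazol-5-yl)sulfonyl]butanoate (KN(SiMe3)2, 1,2-dimethoxyethane, −60 °C) gives the (E)-alkene F5. Shi epoxidation (fructose-derived ketone of the enantiomeric series that attacks the required face, Oxone, K2CO3 buffer) gives the trans-epoxide F6. Camphorsulfonic acid in CH2Cl2 lets the ester carbonyl open the epoxide 5-exo at C14 with inversion, forming lactone D in the hydroxy lactone F7. Mitsunobu azidation (PPh3, diisopropyl azodicarboxylate, diphenylphosphoryl azide) inverts C13 and gives 29.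

Step 13 (semipinacol ring contraction). What may go wrong is diversion of the ionising epoxide before the C3 shift: hydride shift from C25 to a C25 ketone, opening by fluoride or by proton transfer to an allylic alcohol, or epoxide migration along the carbinol. The fallback sets out from 17 and returns at 18. The tertiary alcohol is silylated with 1-(trimethylsilyl)imidazole to the epoxy silyl ether F8, which is rearranged with TiCl4 in CH2Cl2 at −78 °C (Tsuchihashi–Suzuki rearrangement). Silicon instead of a proton is then the electrofuge and no free hydroxyl is present for proton-transfer pathways; aqueous work-up gives ketol 18.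

Further compounds
F1 | step 22 | tert-butyl carbamate of the C13 amine (ring B ketone intact) | CC[C@@H]1[C@H]2OC(=O)[C@@H](C)[C@H]2[C@H](C[C@H]([C@H]4C[C@@H](C)C(=O)O4)NC(=O)OC(C)(C)C)[C@]13C(=O)CCC[C@H]3O[Si](C(C)C)(C(C)C)C(C)C
F2 | step 22 | C28–C22 trimethylsilyl enol ether of F1 | CC[C@@H]1[C@H]2OC(=O)[C@@H](C)[C@H]2[C@H](C[C@H]([C@H]4C[C@@H](C)C(=O)O4)NC(=O)OC(C)(C)C)[C@]13C(O[Si](C)(C)C)=CCC[C@H]3O[Si](C(C)C)(C(C)C)C(C)C
F3 | step 22 | seco acid aldehyde (C28 carboxylic acid on C27, C22 aldehyde) | CC[C@@H]1[C@H]2OC(=O)[C@@H](C)[C@H]2[C@H](C[C@H]([C@H]4C[C@@H](C)C(=O)O4)NC(=O)OC(C)(C)C)[C@@]1(C(=O)O)[C@H](O[Si](C(C)C)(C(C)C)C(C)C)CCC=O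
F4 | step 22 | nine-membered amino acid (N21 bonded to C13 and C22, C28 carboxylic acid) | CC[C@@H]1[C@H]2OC(=O)[C@@H](C)[C@H]2[C@@H]2C[C@H]([C@H]3C[C@@H](C)C(=O)O3)NCCC[C@@H](O[Si](C(C)C)(C(C)C)C(C)C)[C@@]12C(=O)O
F5 | step 18 | (E)-C13=C14 alkene methyl ester | CC[C@@H]1[C@H]2OC(=O)[C@@H](C)[C@H]2[C@H](C/C=C/C[C@@H](C)C(=O)OC)[C@]13C(=O)CCC[C@H]3O[Si](C(C)C)(C(C)C)C(C)C
F6 | step 18 | trans-C13,C14-epoxide methyl ester | CC[C@@H]1[C@H]2OC(=O)[C@@H](C)[C@H]2[C@H](C[C@@H]4O[C@H]4C[C@@H](C)C(=O)OC)[C@]13C(=O)CCC[C@H]3O[Si](C(C)C)(C(C)C)C(C)C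
F7 | step 18 | C13 hydroxy lactone D (C13 epimeric to the azide position) | CC[C@@H]1[C@H]2OC(=O)[C@@H](C)[C@H]2[C@H](C[C@H](O)[C@H]4C[C@@H](C)C(=O)O4)[C@]13C(=O)CCC[C@H]3O[Si](C(C)C)(C(C)C)C(C)C
F8 | step 13 | C28 trimethylsilyl ether of epoxy decalin 17 | CC[C@@H]1[C@H]2OC(=O)[C@@H](C)[C@H]2[C@H](CC=C)[C@]23O[C@@H]3CCC[C@@]12O[Si](C)(C)C
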